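**Retrosynthetic overview**
- Lactone last: the 13-hydroxy-15,16-olide comes from a 13,16-epoxide and the C15 carboxylate. C12/C13 come from a Sharpless epoxidation of a C12 allylic alcohol (Ni/Cr coupling onto a C12 aldehyde), inverted at C12 by a Mitsunobu reaction that also installs the tiglate.
- The C9 quaternary centre and the 8(17)-methylene come from a vinyl conjugate addition/Mannich trapping on a Δ8-7-ketone. The 6α-OH comes from α′-hydroxylation.
- The ring-A tiglate and 4(18)-methylene come from a trans-decalin-1,4-dione (hydride reduction, Wittig, Mitsunobu).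
- The decalin comes from one operation: oxidative dearomatisation of 4-methylveratrole to 2-methoxy-5-methylbenzoquinone, then a chelate-controlled enantioselective Diels–Alder reaction with a 2-silyloxypentadiene; C10 is then epimerised to trans.
- Ring order: ring A (from the arene), ring B (cycloaddition), lactone.

Assumption: the compounds on the Reactants lines that are not made in the route, the ligands and the reagents are commercial. Locants follow clerodane numbering (ring A = C1–C5 and C10; ring B = C5–C10; C11–C16 side chain on C9; C17 on C8, C18 on C4, methyl C19 on C5, methyl C20 on C9); α is the face of the C5 methyl group, β the opposite face.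

**Step 1**
Reactants: 1 (E)-pent-3-en-2-one
Product: 2 (E)-2-(triisopropylsilyloxy)penta-1,3-diene
Conditions: i-Pr3SiOTf, Et3N, Et2O, 0 °C → rt
Reagents that add atoms: triisopropylsilyl triflate, CC(C)[Si](C(C)C)(C(C)C)OS(=O)(=O)C(F)(F)F
Why: Soft enolisation (silyl enol ether formation) removes a proton only from the α-methyl group and gives the cross-conjugated 2-silyloxy diene with the (E)-propenyl unit unchanged.

**Step 2**
Reactants: 3 4-methylveratrole (1,2-dimethoxy-4-methylbenzene); 2 (E)-2-(triisopropylsilyloxy)penta-1,3-diene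
Product: 5 cis-fused Diels–Alder adduct (ring A: 2-methoxy-2-ene-1,4-dione; 5α-methyl; 10α-H; ring B: 7-triisopropylsilyloxy-7-ene; 9β-methyl), via methoxytoluquinone 4 (not isolated)
Conditions: 30% H2O2, HCO2H, 0 °C → rt; extraction into CH2Cl2, NaHCO3 wash, drying; then Sm(OTf)3 (10 mol %), Ph-pybox (12 mol %, the enantiomer that gives adduct 5), 4 Å sieves, 2 (1.5 equiv), CH2Cl2, −78 → −30 °C
Reagents that add atoms: hydrogen peroxide, OO
Why: Proposed new method: performic acid hydroxylates the arene para to the 3-methoxy group and oxidises the resulting p-methoxyphenol to the p-quinone with loss of methanol (oxidative dearomatisation); the quinone then chelates the samarium–pybox Lewis acid through C1=O and the neighbouring methoxy oxygen, which activates only the methyl-bearing double bond, puts the nucleophilic CH2 terminus of the diene on the methyl carbon (endo Diels–Alder) and lets the ligand shield one face so that the quaternary C5 is set; the closest known reactions are lanthanide–pybox-catalysed Diels–Alder reactions of chelating 2-acylquinones with 2-silyloxydienes and the thermal or chelation-controlled regiochemistry of this methoxytoluquinone.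

**Step 3**
Reactants: 5 cis-fused adduct
Product: 6 trans-fused adduct (as 5 but 10β-H)
Conditions: DBU (0.2 equiv), CH2Cl2, rt; crystallisation, mother liquor re-equilibrated
Reagents that add atoms: none
Why: Base-mediated epimerisation through the C1 enolate moves the only enolisable ring-fusion centre (C10) to the trans-fused isomer, as is known for the butadiene adduct of the same quinone; C5 is quaternary, so the ring cannot aromatise.

**Step 4**
Reactants: 6 trans-fused adduct
Product: 7 trans-fused 1,4-dione (5α,9β-dimethyl; 10β-H; 7-triisopropylsilyloxy-7-ene)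
Conditions: SmI2 (4.5 equiv), MeOH, THF, −78 °C
Reagents that add atoms: none
Why: Samarium diiodide reduces the ene-dione to the saturated dione and then cleaves the methoxy group α to the C1 ketone (ketyl formation and β-elimination), leaving the silyl enol ether and C5, C9 and C10 untouched.

**Step 5**
Reactants: 7 trans-fused 1,4-dione
Product: 8 1α-hydroxy-4-ketone (axial alcohol)
Conditions: LiBH(s-Bu)3 (1.05 equiv), THF, −78 °C
Reagents that add atoms: none
Why: The bulky borohydride reduces the less hindered C1 ketone (C4 is flanked by the quaternary C5) from the equatorial β-face, because the axial α-face is blocked by the syn-axial C5 methyl, giving the 1α-alcohol.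

**Step 6**
Reactants: 8 1α-hydroxy-4-ketone
Product: 9 1α-hydroxy-4(18)-methylene compound
Conditions: Ph3PCH3Br, KOtBu, toluene, 90 °C
Reagents that add atoms: methyltriphenylphosphonium bromide, C[P+](c1ccccc1)(c1ccccc1)c1ccccc1.[Br-]
Why: Wittig methylenation of the only remaining ketone; the alkoxide formed in situ and the silyl enol ether do not react with the ylide.

**Step 7**
Reactants: 9 1α-hydroxy-4(18)-methylene compound
Product: 10 1β-tiglate (4(18)-methylene; 7-triisopropylsilyloxy-7-ene)
Conditions: tiglic acid, PPh3, DIAD, toluene, 0 → 60 °C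
Reagents that add atoms: tiglic acid, C/C=C(\C)C(=O)O
Why: Mitsunobu esterification displaces the axial 1α-oxyphosphonium group by tiglate from the β-face (SN2, inversion) and gives the equatorial 1β-ester of the target.

**Step 8**
Reactants: 10 1β-tiglate
Product: 11 1β-tigloyloxy-4(18),8-dien-7-one (methyl on C9; 10β-H)
Conditions: Pd(OAc)2 (1.1 equiv), MeCN, 40 °C
Reagents that add atoms: none
Why: Saegusa–Ito oxidation: the palladium enolate from the silyl enol ether can lose hydride only from C9 (C5 is quaternary), so the Δ8-7-ketone is the only enone.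

**Step 9**
Reactants: 11 1β-tigloyloxy-4(18),8-dien-7-one
Product: 13 6α-hydroxy derivative of 11, via 6β-hydroxy epimer 12 (not isolated)
Conditions: KN(SiMe3)2 (1.15 equiv), THF, −78 °C; 2-(phenylsulfonyl)-3-phenyloxaziridine; AcOH; then DBU (0.3 equiv), toluene, rt
Reagents that add atoms: 2-(phenylsulfonyl)-3-phenyloxaziridine, O=S(=O)(c1ccccc1)N1OC1c1ccccc1
Why: Kinetic deprotonation at the only α′ position (C6) and Davis hydroxylation give the 6-hydroxy ketone from the open β-face; equilibration through the enediol then gives the equatorial 6α-alcohol, which is hydrogen-bonded to the C7 carbonyl.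

**Step 10**
Reactants: 13 6α-hydroxy derivative of 11
Product: 17 6α-triethylsilyloxy-8(17)-methylene-7-ketone with 9β-vinyl and 9α-methyl, via bis-silyl vinyl adduct 14 (not isolated), via Mannich base 15 (not isolated), via methiodide 16 (not isolated)
Conditions: CH2=CHMgBr (3.5 equiv), CuBr·SMe2 (20 mol %), Et3SiCl (3.5 equiv), HMPA, THF, −78 → −30 °C; then Me2N=CH2+ I−, CH2Cl2, rt; MeI; NaHCO3 (aq)
Reagents that add atoms: vinylmagnesium bromide, C=C[Mg]Br; chlorotriethylsilane, CC[Si](Cl)(CC)CC; N,N-dimethylmethyleneiminium iodide, C=[N+](C)C.[I-]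
Why: Copper-catalysed, silyl-chloride-accelerated conjugate addition delivers vinyl to C9 from the β-face, anti to the axial C5 methyl (the sense seen in enolate alkylations at C9 of trans-clerodane decalones), and gives the C7=C8 silyl enol ether regiospecifically; Mukaiyama–Mannich reaction, quaternisation and elimination then give the 8(17)-methylene ketone.

**Step 11**
Reactants: 17 8(17)-methylene-7-ketone with 9β-vinyl
Product: 18 12-aldehyde (9β-CH2CHO)
Conditions: PdCl2(PhCN)2 (12 mol %), CuCl2·2H2O (12 mol %), AgNO2 (6 mol %), O2 (1 atm), t-BuOH/MeNO2 15:1, rt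
Reagents that add atoms: dioxygen, O=O
Why: Nitrite-modified, aldehyde-selective Wacker oxidation puts oxygen on the terminal carbon of the vinyl group on the quaternary centre; the 1,1-disubstituted and electron-poor alkenes do not react.

**Step 12**
Reactants: 19 3-bromobut-3-enoic acid
Product: 20 2-(trimethylsilyl)ethyl 3-bromobut-3-enoate
Conditions: 2-(trimethylsilyl)ethanol, DCC, DMAP (5 mol %), CH2Cl2, 0 °C
Reagents that add atoms: 2-(trimethylsilyl)ethanol, C[Si](C)(C)CCO
Why: Steglich esterification at low temperature, which does not move the vinyl bromide double bond into conjugation.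

**Step 13**
Reactants: 18 12-aldehyde; 20 2-(trimethylsilyl)ethyl 3-bromobut-3-enoate
Product: 21 (12R)-allylic alcohol (12-hydroxy-13(16)-ene; C15 trimethylsilylethyl ester)
Conditions: CrCl2 (10 mol %), Kishi oxazoline–sulfonamide ligand (11 mol %), proton sponge, NiCl2·dmp (2 mol %; dmp = 2,9-dimethyl-1,10-phenanthroline), Mn, Cp2ZrCl2, LiCl, MeCN, rt
Reagents that add atoms: none
Why: Catalytic asymmetric Nozaki–Hiyama–Kishi coupling: nickel activates the vinyl bromide, the alkenylchromium species adds only to the aldehyde, and the chiral ligand on chromium sets C12 as R by reagent control.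

**Step 14**
Reactants: 21 (12R)-allylic alcohol
Product: 22 (12R,13S)-13,16-epoxy-12-ol
Conditions: Ti(OiPr)4 (0.2 equiv), D-(−)-diisopropyl tartrate (0.25 equiv), t-BuOOH, 4 Å sieves, CH2Cl2, −20 °C
Reagents that add atoms: tert-butyl hydroperoxide, CC(C)(C)OO
Why: Sharpless asymmetric epoxidation in its matched kinetic-resolution mode gives the erythro (12R,13S) epoxy alcohol, leaves any (12S) epimer from step 13 unreacted and touches only the allylic-alcohol alkene.

**Step 15**
Reactants: 22 (12R,13S)-13,16-epoxy-12-ol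
Product: 23 (12S,13S)-13,16-epoxy-12-tiglate
Conditions: tiglic acid, PPh3, DIAD (premixed), toluene, 0 °C → rt
Reagents that add atoms: tiglic acid, C/C=C(\C)C(=O)O
Why: Mitsunobu inversion of the erythro epoxy alcohol (SN2 at C12) gives the threo (12S,13S) arrangement and installs the second tiglate in the same operation.

**Step 16**
Reactants: 23 (12S,13S)-13,16-epoxy-12-tiglate
Product: 26 CNP0233387.1, via epoxy acid 24 (not isolated), via iodohydrin acid 25 (not isolated)
Conditions: TASF (2.5 equiv), DMF, 0 °C; then AcOH (3 equiv), LiI (1.5 equiv), 40 °C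
Reagents that add atoms: none
Why: Fluoride cleaves the trimethylsilylethyl ester (loss of ethene) and the triethylsilyl ether; iodide then opens the epoxide at the primary C16 (SN2) and the carboxylate displaces iodide in a 5-exo-tet lactonisation, so the C13–O bond is never broken and C13 keeps its configuration.

**Compound list**
1 | (E)-pent-3-en-2-one | C/C=C/C(C)=O | starting material
2 | (E)-2-(triisopropylsilyloxy)penta-1,3-diene | C=C(O[Si](C(C)C)(C(C)C)C(C)C)/C=C/C | intermediate
3 | 4-methylveratrole | Cc1ccc(OC)c(OC)c1 | starting material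
4 | 2-methoxy-5-methyl-1,4-benzoquinone | COC1=CC(=O)C(C)=CC1=O | intermediate
5 | cis-fused adduct (5α-Me, 10α-H, 9β-Me) | O=C1C=C(OC)C(=O)[C@@H]2[C@@]1(C)CC(O[Si](C(C)C)(C(C)C)C(C)C)=C[C@@H]2C | intermediate
6 | trans-fused adduct (10β-H) | O=C1C=C(OC)C(=O)[C@H]2[C@@]1(C)CC(O[Si](C(C)C)(C(C)C)C(C)C)=C[C@@H]2C | intermediate
7 | trans-fused 1,4-dione | O=C1CCC(=O)[C@H]2[C@@]1(C)CC(O[Si](C(C)C)(C(C)C)C(C)C)=C[C@@H]2C | intermediate
8 | 1α-hydroxy-4-ketone | O=C1CC[C@H](O)[C@H]2[C@@]1(C)CC(O[Si](C(C)C)(C(C)C)C(C)C)=C[C@@H]2C | intermediate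
9 | 1α-hydroxy-4(18)-methylene compound | C=C1CC[C@H](O)[C@H]2[C@@]1(C)CC(O[Si](C(C)C)(C(C)C)C(C)C)=C[C@@H]2C | intermediate
10 | 1β-tiglate, 7-silyl enol ether | C=C1CC[C@@H](OC(=O)/C(C)=C/C)[C@H]2[C@@]1(C)CC(O[Si](C(C)C)(C(C)C)C(C)C)=C[C@@H]2C | intermediate
11 | 1β-tigloyloxy-4(18),8-dien-7-one | C=C1CC[C@@H](OC(=O)/C(C)=C/C)[C@H]2[C@@]1(C)CC(=O)C=C2C | intermediate
12 | 6β-hydroxy derivative of 11 | C=C1CC[C@@H](OC(=O)/C(C)=C/C)[C@H]2[C@@]1(C)[C@H](O)C(=O)C=C2C | intermediate
13 | 6α-hydroxy derivative of 11 | C=C1CC[C@@H](OC(=O)/C(C)=C/C)[C@H]2[C@@]1(C)[C@@H](O)C(=O)C=C2C | intermediate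
14 | 6α-triethylsilyloxy 7-triethylsilyl enol ether, 9β-vinyl | C=C1CC[C@@H](OC(=O)/C(C)=C/C)[C@H]2[C@@]1(C)[C@@H](O[Si](CC)(CC)CC)C(O[Si](CC)(CC)CC)=C[C@]2(C)C=C | intermediate
15 | 8-(dimethylaminomethyl)-7-ketone (C8 epimers) | C=C1CC[C@@H](OC(=O)/C(C)=C/C)[C@H]2[C@@]1(C)[C@@H](O[Si](CC)(CC)CC)C(=O)C(CN(C)C)[C@]2(C)C=C | intermediate
16 | trimethylammonium iodide of 15 | C=C1CC[C@@H](OC(=O)/C(C)=C/C)[C@H]2[C@@]1(C)[C@@H](O[Si](CC)(CC)CC)C(=O)C(C[N+](C)(C)C)[C@]2(C)C=C.[I-] | intermediate
17 | 6α-triethylsilyloxy-8(17)-methylene-7-ketone, 9β-vinyl | C=C1CC[C@@H](OC(=O)/C(C)=C/C)[C@H]2[C@@]1(C)[C@@H](O[Si](CC)(CC)CC)C(=O)C(=C)[C@]2(C)C=C | intermediate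
18 | 12-aldehyde | C=C1CC[C@@H](OC(=O)/C(C)=C/C)[C@H]2[C@@]1(C)[C@@H](O[Si](CC)(CC)CC)C(=O)C(=C)[C@]2(C)CC=O | intermediate
19 | 3-bromobut-3-enoic acid | C=C(Br)CC(=O)O | starting material
20 | 2-(trimethylsilyl)ethyl 3-bromobut-3-enoate | C=C(Br)CC(=O)OCC[Si](C)(C)C | intermediate
21 | (12R)-allylic alcohol | C=C1CC[C@@H](OC(=O)/C(C)=C/C)[C@H]2[C@@]1(C)[C@@H](O[Si](CC)(CC)CC)C(=O)C(=C)[C@]2(C)C[C@@H](O)C(=C)CC(=O)OCC[Si](C)(C)C | intermediate
22 | (12R,13S)-13,16-epoxy-12-ol | C=C1CC[C@@H](OC(=O)/C(C)=C/C)[C@H]2[C@@]1(C)[C@@H](O[Si](CC)(CC)CC)C(=O)C(=C)[C@]2(C)C[C@@H](O)[C@]1(CC(=O)OCC[Si](C)(C)C)CO1 | intermediate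
23 | (12S,13S)-13,16-epoxy-12-tiglate | C=C1CC[C@@H](OC(=O)/C(C)=C/C)[C@H]2[C@@]1(C)[C@@H](O[Si](CC)(CC)CC)C(=O)C(=C)[C@]2(C)C[C@H](OC(=O)/C(C)=C/C)[C@]1(CC(=O)OCC[Si](C)(C)C)CO1 | intermediate
24 | epoxy acid (6α-OH free, C15 acid) | C=C1CC[C@@H](OC(=O)/C(C)=C/C)[C@H]2[C@@]1(C)[C@@H](O)C(=O)C(=C)[C@]2(C)C[C@H](OC(=O)/C(C)=C/C)[C@]1(CC(=O)O)CO1 | intermediate
25 | iodohydrin acid (13-hydroxy-16-iodo) | C=C1CC[C@@H](OC(=O)/C(C)=C/C)[C@H]2[C@@]1(C)[C@@H](O)C(=O)C(=C)[C@]2(C)C[C@H](OC(=O)/C(C)=C/C)[C@@](O)(CI)CC(=O)O | intermediate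
26 | CNP0233387.1 | C=C1CC[C@@H](OC(=O)/C(C)=C/C)[C@H]2[C@@]1(C)[C@@H](O)C(=O)C(=C)[C@]2(C)C[C@H](OC(=O)/C(C)=C/C)[C@@]1(O)COC(=O)C1 | target

**Step count and risks**
Total steps: 16. Longest linear sequence: 15 (steps 1–11 and 13–16).

The three steps most likely to fail:

Step 2. The chelate-controlled asymmetric cycloaddition is unprecedented for this quinone, the sense of induction of the ligand has to be confirmed, and the crude quinone may inhibit the catalyst. The fallback sets out from 4 (crystallised after the peracid oxidation of 3) and 2 and comes back at 8. The cycloaddition is run thermally without catalyst (toluene, 80 °C; same regiochemistry), and racemic 5 is taken through steps 3–5. Racemic 8 is esterified with (S)-O-methylmandelic acid (DCC, DMAP) to two separable diastereomers, the (S)-O-methylmandelate of 8 F1 and the (S)-O-methylmandelate of ent-8 F2. LiOH hydrolysis of F1 returns enantiopure 8.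

Step 7. SN2 at the axial, peri-hindered C1 competes with elimination. The fallback sets out from 9 and comes back at 10. Dess–Martin oxidation gives the 1-ketone F3; a ketoreductase (NADPH, i-PrOH) chosen to deliver hydride to the hindered α-face gives the 1β-alcohol F4; tigloyl chloride, DMAP and pyridine then give 10.

Step 10. The conjugate addition must form a congested quaternary centre with the right face selectivity. The fallback sets out from 13 and comes back at 18. Et3SiOTf/2,6-lutidine gives the 6-O-triethylsilyl enone F5. CH2=CHCH2MgBr/CeCl3 adds to C7 from the β-face to give the 7β-allyl-7α-ol F6. KH/18-crown-6 starts an anionic oxy-Cope rearrangement that carries the allyl group suprafacially to C9, and the enolate is trapped with Me2N=CH2+ I− as the allyl Mannich base F7. MeI gives its methiodide F8, and NaHCO3 gives the 9β-allyl 8(17)-methylene ketone F9. OsO4 (cat.)/NaIO4/2,6-lutidine cleaves the monosubstituted alkene to 18.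

**Further compounds**
F1 | step 2 | (S)-O-methylmandelate of 8 | O=C1CC[C@H](OC(=O)[C@@H](OC)c3ccccc3)[C@H]2[C@@]1(C)CC(O[Si](C(C)C)(C(C)C)C(C)C)=C[C@@H]2C
F2 | step 2 | (S)-O-methylmandelate of ent-8 | O=C1CC[C@@H](OC(=O)[C@@H](OC)c3ccccc3)[C@@H]2[C@]1(C)CC(O[Si](C(C)C)(C(C)C)C(C)C)=C[C@H]2C
F3 | step 7 | 1-ketone from 9 | C=C1CCC(=O)[C@H]2[C@@]1(C)CC(O[Si](C(C)C)(C(C)C)C(C)C)=C[C@@H]2C
F4 | step 7 | 1β-alcohol (C1 epimer of 9) | C=C1CC[C@@H](O)[C@H]2[C@@]1(C)CC(O[Si](C(C)C)(C(C)C)C(C)C)=C[C@@H]2C
F5 | step 10 | 6-O-triethylsilyl ether of 13 | C=C1CC[C@@H](OC(=O)/C(C)=C/C)[C@H]2[C@@]1(C)[C@@H](O[Si](CC)(CC)CC)C(=O)C=C2C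
F6 | step 10 | 7β-allyl-7α-ol | C=C1CC[C@@H](OC(=O)/C(C)=C/C)[C@H]2[C@@]1(C)[C@@H](O[Si](CC)(CC)CC)[C@](O)(CC=C)C=C2C
F7 | step 10 | allyl Mannich base | C=C1CC[C@@H](OC(=O)/C(C)=C/C)[C@H]2[C@@]1(C)[C@@H](O[Si](CC)(CC)CC)C(=O)C(CN(C)C)[C@]2(C)CC=C
F8 | step 10 | methiodide of F7 | C=C1CC[C@@H](OC(=O)/C(C)=C/C)[C@H]2[C@@]1(C)[C@@H](O[Si](CC)(CC)CC)C(=O)C(C[N+](C)(C)C)[C@]2(C)CC=C.[I-]
F9 | step 10 | 9β-allyl 8(17)-methylene ketone | C=C1CC[C@@H](OC(=O)/C(C)=C/C)[C@H]2[C@@]1(C)[C@@H](O[Si](CC)(CC)CC)C(=O)C(=C)[C@]2(C)CC=C
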